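(All runs were generated by integration for an exercise.)

Read the clock first: in the cedar run target stands at 3% after 4.00 min, with each reading good to 1.5 percentage points. I take that slow start as the wait for gas to dissolve.

the same everywhere: gas phase 14 mM (held)
- cedar: starting material 0.090 M; protic impurity 0.18 M; run made earlier
- ash: starting material 0.14 M; protic impurity 0.18 M; run made earlier
- larch: starting material 0.18 M; protic impurity 0.36 M; run made earlier
- flask: starting material 0.18 M; protic impurity 0.180 M; time 40 min

| run | time / min | target / % |
|---|---|---|
| cedar | 2.00 | 3 |
| cedar | 3.00 | 2 |
| cedar | 4.00 | 3 |
| cedar | 6.00 | 7 |
| cedar | 10.0 | 9 |
| cedar | 15.0 | 13 |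
| cedar | 25.0 | 19 |
| ash | 2.00 | 1 |
| ash | 3.00 | 1 |
| ash | 4.00 | 1 |
| ash | 6.00 | 4 |
| ash | 10.0 | 6 |
| ash | 15.0 | 12 |
| ash | 25.0 | 16 |
| larch | 2.00 | 3 |
| larch | 4.00 | 3 |
| larch | 6.00 | 2 |
| larch | 12.0 | 4 |
| larch | 25.0 | 7 |

(each reading ± 1.5 percentage points)

- percentages count the starting material that a species holds: one homo dimer counts as two
- at the start none of the gas is dissolved
- what may be going on: gas phase <-> dissolved gas; starting material + dissolved gas <-> target; starting material -> side product; 2 starting material -> homo dimer; starting material + protic impurity -> quenched substrate

- target at 40 min, in percent of the starting material charged
- concentration of dissolved gas in solution at 20 min, in percent of saturation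
- the change that raises the amount of target at 40 min, in percent of the starting material charged most ("none" if none brings more than 2 percentage points) (north / west / none)
- amount of target at 40 min, in percent of the starting material charged, after north

- north: doubling the saturation concentration of gas phase, all else as stated
- west: doubling the transfer coefficient of the gas phase, all else as stated

Here is my own reckoning, with the flask built one process at a time. Take the main step first, gas in and target out. After the wait, cedar climbs, as a fraction of its charge, at

slope = (last reading − reading at the end of the wait) / elapsed time = 0.00762 /min

Run on as a straight line from 4.00 min to 40 min, with cedar's slope lent to the flask, this gives 27.4%.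

Now add the protic impurity. The larch run has the same charge of starting material as the flask and twice its impurity, and it reads 7% at 25.0 min. Suppose the impurity acts as a pseudo-first-order loss. Starting material then lives for a time proportional to one over c(protic impurity), and the target made in that life scales the same way. So I carry the impurity product, target percent times c(protic impurity), read from larch with its scatter and taking that last reading as larch's end value:

impurity product = 7% × 0.36 M = 0.0252 M

target in the flask = impurity product / 0.180 M = 14.0%

That is less than the straight line gave.

Last come side product and homo dimer, which take starting material too but stand in no reading. I add no figure for them and let 14.0% stand as my estimate.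

The forecast is higher than my figure: 21% of target, 60% of saturation at 20 min, north as the best change, and 35% after it. One of its grounds was that “quenching is the main loss”.

The flask gives 10.9% of target at 40 min and 43.0% of saturation at 20 min. The best change is north, worth 7.8 points against 5.1 points for west, and 18.7% stands after it.

    gas phase ⇌ dissolved gas, rate k1*(csat - [dissolved gas]) (kL = 0.110 /min)
    starting material + dissolved gas ⇌ target (K = 500 /M, k = 11.0 /M/min)
    starting material → side product (k = 0.0590 /min)
    2 starting material → homo dimer (k = 0.0370 /M/min)
    starting material + protic impurity → quenched substrate (k = 0.360 /M/min)

The flask's own impurity product is 0.0196 M, and at 40.0 min it holds 44.4% side product beside 38.6% quenched substrate. Now take the neighbouring flask, the same recipe with 0.45 M of protic impurity. The larch product divided by that amount gives 5.60%. At 40.0 min this neighbour holds 27.0% side product, 64.1% quenched substrate and 5.59% target, so its impurity product, more than the flask's, is 0.0252 M.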